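As the chemist in charge of the amber flask, I had to choose what to change in its next charge. The aim was a faster rate at the asked conversion.

the same everywhere: reagent 0.162 M; free catalyst 0.17 mM

| charge | substrate | remark |
|---|---|---|
| amber | 0.17 M | the very flask that is asked about, followed so far |
| red | 0.34 M | run made earlier |
| flask | 0.17 M |  |

- amber (time / s: product / %, substrate / %): 10.0: 2.9, 98.0; 12.0: 3.1, 95.8; 20.0: 4.4, 94.2; 25.0: 6.8, 91.3; 40.0: 11.0, 88.8; 60.0: 15.2, 84.2; 90.0: 22.7, 78.0
- red (time / min: product / %, substrate / %): 0.417: 5.1, 95.1; 0.667: 6.2, 92.8; 1.00: 9.9, 89.0; 1.50: 12.5, 86.4; 2.50: 20.2, 80.2; 4.00: 28.0, 71.6; 6.00: 34.1, 66.2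

(each reading ± 1 percentage point)

1. apparent order in reagent when 50% of the substrate are converted (percent change of the rate of making product for one percent more reagent charged)
2. apparent order in free catalyst when 50% of the substrate are converted (percent change of the rate of making product for one percent more free catalyst charged)

- no earlier run changes the charge of free catalyst; that part of a forecast is a guess
- no earlier run changes the charge of reagent; that part of a forecast is a guess

Substrate looked like a weak handle. The red run held 0.34 M against the amber run's 0.17 M, yet the product at 1.00 min was 0.0337 M in the red run and 0.0258 M in the amber run at 60.0 s, a ratio of 1.30.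

So I wrote the balance of the reagent, the limiting reagent here, taking one reagent per product:

reagent not yet turned into product = 0.162 M − 50% × 0.17 M = 0.0770 M

leverage = 0.162 M / 0.0770 M = 2.10

The leverage is the percent by which the unused reagent grows for one percent more charged, at fixed conversion.

The red run showed what that was worth. The red run's rate read from 1.00 min to 2.50 min was 2.25 times its rate read from 4.00 min to 6.00 min. Its mean unused reagent over the first interval was 1.96 times that over the second. I read that as about first order in unused reagent, so my order in reagent was 2.10. For free catalyst I guessed first order, since no run varied it. My order in reagent stood above the first order I guessed for free catalyst, so I chose more reagent and left substrate and free catalyst as they were.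

The forecast was 1.95 in reagent, lower than my figure, and 0.95 in free catalyst, holding that “the reagent step is turnover-limiting”.

The amber flask gave 1.7 in reagent and 1.2 in free catalyst. Its reagent order was higher than its catalyst order but lower than the leverage.

    substrate + free catalyst → catalyst intermediate A (k = 2500 /M/min)
    reagent + catalyst intermediate A → catalyst intermediate B (k = 2100 /M/min)
    catalyst intermediate B ⇌ free catalyst + product (K = 7.70 M, k = 2100 /min)
    reagent ⇌ dormant form (K = 0.990, k = 0.0720 /min)

The dormant form, which I had not named, stood at 0.0246 M in the amber flask at 4.00 min. At 8.00 min the amber flask held 67.4% product, so the balance gave 0.0474 M not yet turned into product, a leverage of 3.42. Of that amount, the reagent itself was 0.0204 M and the dormant form 0.0271 M.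

(The numbers in the tables were generated by integration with constants of no real substance; scatter was added.)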